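A direct plan would keep (+)-catechin as the lower unit and close ring C of the upper unit last.
It would turn catechin in seven steps into the C8 enol acetate A2, build the mixed aryl methyl acetal A1 that carries rings A and B, ionise A1 with a chiral acid and join the cation to A2 in a formal [4+2] (oxa-Povarov) reaction to the flavan A3; deacetylation and hydrogenolysis would follow.
First weak step, the chiral-acid [4+2] union of A1 and A2: an enol ester has not served as the 2π partner, the acetal should lose its aryloxy group (ring A) more readily than its methoxy group, and one chiral anion would have to set C2, C3 and C4 at once in a reaction with no racemic precedent.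
Second weak step, the seven-step linear conversion of catechin into A2 (bromination, two benzylations, bromine–lithium exchange with formylation, boron–Wittig olefination, trifluoroborate formation, copper-mediated acetoxylation): it only hangs two carbons on C8 and builds no stereocenter.
Third weak step, the making of A1: a racemic, hydrolytically labile mixed O,O-acetal, assembled through a moisture-sensitive halide exchange after a Dakin oxidation has supplied its phenol half.

**Retrosynthetic overview**
Ring C of the upper unit (O1, C2 with aryl, C3 with OH, C4 bonded to C8 of catechin, all trans, on a 7,8-dioxygenated ring A without a 5-oxygen) is the hydroboration product of a 4-aryl-4H-chromene, so the upper unit is cut back to a flat 2-arylbenzopyrylium (flavylium) salt.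
Key disconnection: the interflavan bond C4–C8, formed by adding C8–H of tetra-O-benzylcatechin to C4 of the flavylium cation under control of a chiral binaphthyl phosphate anion; this one facial choice sets C4, and C2 and C3 follow from it in a single syn hydroboration anti to the new C4 aryl group.
Ring order: rings A and B are bought as 2,3,4-trihydroxybenzaldehyde and 3,4-dihydroxyacetophenone; ring C is closed first, as an aromatic pyrylium (C3–C4 by acid aldol condensation, then O1–C2); the catechin rings are bought; ring C is saturated last.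
No enol ester, no mixed acetal and no functionalisation of catechin beyond O-benzylation are needed; the only unprecedented element is the facial bias of a bond formation that is itself known, and the steps around it are classical.

Key step: step 5

Remark: which antipode of the binaphthyl phosphoric acid is matched with (+)-catechin for the (4S) adduct cannot be predicted with confidence; the (R) acid is written and its mirror image would be used if it proves to be the matched one. The SMILES of ion pair 9 does not encode the axis of the anion, which is given in its name; borane 11 is drawn as the monoalkylborane.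

Step 1
Reactants: 1 2,3,4-trihydroxybenzaldehyde
Product: 2 3,4-bis(benzyloxy)-2-hydroxybenzaldehyde
Conditions: BnBr (2.05 equiv), K2CO3, DMF, rt
Reagents that add atoms: benzyl bromide, BrCc1ccccc1
Why: Williamson ether synthesis in which the 4-OH (para to the formyl group, most acidic) and the 3-OH are alkylated, while the 2-OH, held in a hydrogen bond to the formyl oxygen, should stay free when only two equivalents of halide are used.

Step 2
Reactants: 3 3,4-dihydroxyacetophenone
Product: 4 3,4-bis(benzyloxy)acetophenone
Conditions: BnBr, K2CO3, DMF, 60 °C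
Reagents that add atoms: benzyl bromide, BrCc1ccccc1
Why: Williamson ether synthesis of both phenols under carbonate conditions that leave the methyl ketone untouched.

Step 3
Reactants: 2 3,4-bis(benzyloxy)-2-hydroxybenzaldehyde; 4 3,4-bis(benzyloxy)acetophenone
Product: 6 7,8-bis(benzyloxy)-2-[3,4-bis(benzyloxy)phenyl]chromenylium tetrafluoroborate, via chalcone 5 (not isolated)
Conditions: HBF4 (48% aq.), AcOH, rt, 48 h; Et2O, filtration
Reagents that add atoms: tetrafluoroboric acid, [H+].F[B-](F)(F)F
Why: Acid-catalysed crossed aldol condensation and cyclodehydration (Robinson flavylium synthesis), in which the enol of 4 adds to protonated 2 to form C3–C4, chalcone 5 isomerises about its protonated double bond, the 2-OH adds to the carbonyl carbon to form O1–C2 and loss of water gives the aromatic benzopyrylium, which should precipitate as its tetrafluoroborate while the benzyl aryl ethers withstand this acid at room temperature.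

Step 4
Reactants: 7 (+)-catechin
Product: 8 (2R,3S)-5,7-bis(benzyloxy)-2-[3,4-bis(benzyloxy)phenyl]chroman-3-ol
Conditions: BnBr, K2CO3, DMF, 0 °C → rt
Reagents that add atoms: benzyl bromide, BrCc1ccccc1
Why: Williamson etherification of the four phenols only, since carbonate neither deprotonates the C3 alcohol nor epimerises C2.

Step 5
Reactants: 6 7,8-bis(benzyloxy)-2-[3,4-bis(benzyloxy)phenyl]chromenylium tetrafluoroborate; 8 (2R,3S)-5,7-bis(benzyloxy)-2-[3,4-bis(benzyloxy)phenyl]chroman-3-ol
Product: 10 (2R,3S)-5,7-bis(benzyloxy)-2-[3,4-bis(benzyloxy)phenyl]-8-{(4S)-7,8-bis(benzyloxy)-2-[3,4-bis(benzyloxy)phenyl]-4H-chromen-4-yl}chroman-3-ol, via flavylium phosphate ion pair 9 (not isolated)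
Conditions: (R)-3,3'-bis(2,4,6-triisopropylphenyl)-1,1'-binaphthyl-2,2'-diyl hydrogen phosphate (10 mol %), Na2CO3 (powder), toluene/cyclohexane, −20 °C, dark, argon; solid 6 added in portions to 8 (1.2 equiv); filtration through basic Al2O3
Reagents that add atoms: none
Why: Proposed new method: the lipophilic phosphate anion extracts the insoluble flavylium cation of 6 into the non-polar phase as contact ion pair 9, C8 of 8 (between O1 and the 7-benzyloxy group) adds to C4 of the cation in a Friedel–Crafts-type dearomatising arylation of the pyrylium ring, and the arenium proton passes to the phosphate and on to Na2CO3, which returns the anion. The closest known reactions are the uncatalysed C4 arylation of flavylium salts by phloroglucinol-type arenes including catechin, chiral-anion phase-transfer catalysis with insoluble cationic electrophiles, and chiral-phosphate-controlled hydride addition to C4 of benzopyrylium ion pairs; facial control of an arene addition to a flavylium ion by a chiral anion has not been shown. No ring is closed: the step forms the interflavan bond C4–C8 and leaves ring C as a 4H-chromene whose enol ether carries the rest of the stereochemical programme. C4 (S) is the only new stereocenter and is to be set by the anion, which covers one face of the planar cation and is tied to the nucleophile by a hydrogen bond from the free 3-OH of 8; the catechin stereocenters make the two transition states diastereomeric, so the matched antipode of the acid can be chosen and the minor C4 epimer removed as a diastereomer. The step needs attack at C4 and not C2 (secured by the 2-aryl group and the soft arene nucleophile), at C8 and not C6 of 8 (secured by the higher nucleophilicity of C8 in 5,7-di-O-benzylated catechin, as in Lewis-acid procyanidin couplings) and no hydride transfer from 10 to unreacted cation (secured by the low concentration of dissolved cation under solid–liquid phase transfer and by the excess of 8).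

Step 6
Reactants: 10 (2R,3S)-5,7-bis(benzyloxy)-2-[3,4-bis(benzyloxy)phenyl]-8-{(4S)-7,8-bis(benzyloxy)-2-[3,4-bis(benzyloxy)phenyl]-4H-chromen-4-yl}chroman-3-ol
Product: 12 (2R,3S,4S)-7,8-bis(benzyloxy)-2-[3,4-bis(benzyloxy)phenyl]-4-[(2R,3S)-5,7-bis(benzyloxy)-2-[3,4-bis(benzyloxy)phenyl]-3-hydroxychroman-8-yl]chroman-3-ol, via C3 alkylborane 11 (not isolated)
Conditions: BH3·SMe2, THF, 0 °C → rt; then aq. NaOH, H2O2, 0 °C
Reagents that add atoms: hydrogen peroxide, OO
Why: Hydroboration–oxidation of a cyclic enol ether, in which boron adds to C3 (β to O1 and away from the benzylic C2) and hydrogen to C2 in a syn addition on the face opposite the pseudo-axial C4 aryl group, and oxidation with retention should give the 3-OH trans to both aryl groups, so that C3 (S) and C2 (R) are set together by relay from C4.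

Step 7
Reactants: 12 (2R,3S,4S)-7,8-bis(benzyloxy)-2-[3,4-bis(benzyloxy)phenyl]-4-[(2R,3S)-5,7-bis(benzyloxy)-2-[3,4-bis(benzyloxy)phenyl]-3-hydroxychroman-8-yl]chroman-3-ol
Product: 13 (2R,3S,4S)-2-(3,4-dihydroxyphenyl)-4-[(2R,3S)-2-(3,4-dihydroxyphenyl)-3,5,7-trihydroxychroman-8-yl]chroman-3,7,8-triol (CNP0231186.1)
Conditions: H2 (1 atm), Pd(OH)2/C, THF/MeOH/H2O, rt; filtration under argon, lyophilisation
Reagents that add atoms: none
Why: Hydrogenolysis of the eight benzyl ethers over Pd(OH)2/C under neutral conditions, in which the benzylic C2–O1 bonds and the C4–C8 bond of flavans are expected to persist, so no stereocenter is touched.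

**Compound list**

1 | 2,3,4-trihydroxybenzaldehyde | O=Cc1ccc(O)c(O)c1O | starting material
2 | 3,4-bis(benzyloxy)-2-hydroxybenzaldehyde | O=Cc1ccc(OCc2ccccc2)c(OCc2ccccc2)c1O | intermediate
3 | 3,4-dihydroxyacetophenone | CC(=O)c1ccc(O)c(O)c1 | starting material
4 | 3,4-bis(benzyloxy)acetophenone | CC(=O)c1ccc(OCc2ccccc2)c(OCc2ccccc2)c1 | intermediate
5 | (E)-3-[3,4-bis(benzyloxy)-2-hydroxyphenyl]-1-[3,4-bis(benzyloxy)phenyl]prop-2-en-1-one, chalcone (not isolated) | O=C(/C=C/c1ccc(OCc2ccccc2)c(OCc2ccccc2)c1O)c1ccc(OCc2ccccc2)c(OCc2ccccc2)c1 | intermediate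
6 | 7,8-bis(benzyloxy)-2-[3,4-bis(benzyloxy)phenyl]chromenylium tetrafluoroborate (flavylium salt) | F[B-](F)(F)F.c1ccccc1COc1ccc(cc1OCc1ccccc1)-c1ccc2ccc(OCc3ccccc3)c(OCc3ccccc3)c2[o+]1 | intermediate
7 | (+)-catechin, (2R,3S) | Oc1cc(O)c2c(c1)O[C@H](c1ccc(O)c(O)c1)[C@@H](O)C2 | starting material
8 | (2R,3S)-5,7-bis(benzyloxy)-2-[3,4-bis(benzyloxy)phenyl]chroman-3-ol (5,7,3',4'-tetra-O-benzylcatechin) | c1c(OCc3ccccc3)cc(OCc3ccccc3)c2c1O[C@H](c1ccc(OCc3ccccc3)c(OCc3ccccc3)c1)[C@@H](O)C2 | intermediate
9 | 7,8-bis(benzyloxy)-2-[3,4-bis(benzyloxy)phenyl]chromenylium (R)-3,3'-bis(2,4,6-triisopropylphenyl)-1,1'-binaphthyl-2,2'-diyl phosphate, contact ion pair (not isolated) | c1ccccc1COc1ccc(cc1OCc1ccccc1)-c1ccc2ccc(OCc3ccccc3)c(OCc3ccccc3)c2[o+]1.[O-]P1(=O)Oc2c(-c4c(C(C)C)cc(C(C)C)cc4C(C)C)cc3ccccc3c2-c2c3ccccc3cc(-c4c(C(C)C)cc(C(C)C)cc4C(C)C)c2O1 | intermediate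
10 | (2R,3S)-5,7-bis(benzyloxy)-2-[3,4-bis(benzyloxy)phenyl]-8-{(4S)-7,8-bis(benzyloxy)-2-[3,4-bis(benzyloxy)phenyl]-4H-chromen-4-yl}chroman-3-ol | c1ccccc1COc1ccc(C2=C[C@H](c3c(OCc4ccccc4)cc(OCc4ccccc4)c4c3O[C@H](c3ccc(OCc5ccccc5)c(OCc5ccccc5)c3)[C@@H](O)C4)c3ccc(OCc4ccccc4)c(OCc4ccccc4)c3O2)cc1OCc1ccccc1 | intermediate
11 | C3 alkylborane: 12 with BH2 in place of the upper 3-OH, boron trans to the C2 and C4 aryl groups (not isolated) | c1ccccc1COc1ccc([C@H]2Oc3c(ccc(OCc4ccccc4)c3OCc3ccccc3)[C@@H](c3c(OCc4ccccc4)cc(OCc4ccccc4)c4c3O[C@H](c3ccc(OCc5ccccc5)c(OCc5ccccc5)c3)[C@@H](O)C4)[C@@H]2B)cc1OCc1ccccc1 | intermediate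
12 | (2R,3S,4S)-7,8-bis(benzyloxy)-2-[3,4-bis(benzyloxy)phenyl]-4-[(2R,3S)-5,7-bis(benzyloxy)-2-[3,4-bis(benzyloxy)phenyl]-3-hydroxychroman-8-yl]chroman-3-ol (octa-O-benzyl ether of the target) | c1ccccc1COc1ccc([C@H]2Oc3c(ccc(OCc4ccccc4)c3OCc3ccccc3)[C@@H](c3c(OCc4ccccc4)cc(OCc4ccccc4)c4c3O[C@H](c3ccc(OCc5ccccc5)c(OCc5ccccc5)c3)[C@@H](O)C4)[C@@H]2O)cc1OCc1ccccc1 | intermediate
13 | (2R,3S,4S)-2-(3,4-dihydroxyphenyl)-4-[(2R,3S)-2-(3,4-dihydroxyphenyl)-3,5,7-trihydroxychroman-8-yl]chroman-3,7,8-triol, CNP0231186.1 | Oc1ccc([C@H]2Oc3c(ccc(O)c3O)[C@@H](c3c(O)cc(O)c4c3O[C@H](c3ccc(O)c(O)c3)[C@@H](O)C4)[C@@H]2O)cc1O | target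

**Step count and risks**

Total step count: 7. Longest linear sequence: 5 steps (steps 1, 3, 5, 6 and 7, from 2,3,4-trihydroxybenzaldehyde).

Steps most likely to fail:

Step 5 (Proposed new method). The chiral anion may fail to distinguish the two faces of the flavylium cation, so that C4 forms with little selectivity, and product may pass hydride to unreacted cation. The fallback uses known chemistry and sets out from 6 and 8. The condensation would be run without the chiral acid (NaHCO3, MeCN/CH2Cl2, 0 °C), the known C4 arylation of flavylium salts by phloroglucinol-type arenes. It should give 10 together with its C4 epimer, the (4R)-4H-chromene F1. The mixture would be hydroborated as in step 6 to 12 and the (2S,3R,4R)-configured octa-O-benzyl diastereomer F2. These differ at three stereocenters beside a fixed catechin unit and would be separated by chromatography. The sequence comes back to the route at 12, with the configuration secured by separation in place of induction.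

Step 6. In the C3 borane the boron stands anti to the C2–O1 bond, so elimination of the phenoxide with opening of ring C could compete with oxidation. The fallback sets out from 10. Syn dihydroxylation with OsO4 (cat.) and N-methylmorpholine N-oxide, anti to the C4 aryl group, would give the 2,3-diol hemiketal F3. Ionic reduction (Et3SiH, BF3·OEt2, CH2Cl2, −78 °C) through the C2 oxocarbenium ion, with axial hydride delivery that leaves the C2 aryl group equatorial, would come back to the route at 12.

Step 3. Isomerisation of chalcone 5 about its double bond may be slow under acid, and long exposure could cost benzyl groups. The fallback sets out from 2 and 4. A base-mediated Claisen–Schmidt condensation (KOH, EtOH, rt) would give 5 as an isolated solid. Irradiation with blue light in CH2Cl2 with one equivalent of HBF4·OEt2 would then drive photoisomerisation and ring closure in a short contact with acid, coming back to the route at 6. This path makes no compound outside the list (F0).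

Further compounds
F1 | step 5 | (2R,3S)-5,7-bis(benzyloxy)-2-[3,4-bis(benzyloxy)phenyl]-8-{(4R)-7,8-bis(benzyloxy)-2-[3,4-bis(benzyloxy)phenyl]-4H-chromen-4-yl}chroman-3-ol, C4 epimer of 10 | c1ccccc1COc1ccc(C2=C[C@@H](c3c(OCc4ccccc4)cc(OCc4ccccc4)c4c3O[C@H](c3ccc(OCc5ccccc5)c(OCc5ccccc5)c3)[C@@H](O)C4)c3ccc(OCc4ccccc4)c(OCc4ccccc4)c3O2)cc1OCc1ccccc1
F2 | step 5 | (2S,3R,4R)-7,8-bis(benzyloxy)-2-[3,4-bis(benzyloxy)phenyl]-4-[(2R,3S)-5,7-bis(benzyloxy)-2-[3,4-bis(benzyloxy)phenyl]-3-hydroxychroman-8-yl]chroman-3-ol, diastereomer of 12 | c1ccccc1COc1ccc([C@@H]2Oc3c(ccc(OCc4ccccc4)c3OCc3ccccc3)[C@H](c3c(OCc4ccccc4)cc(OCc4ccccc4)c4c3O[C@H](c3ccc(OCc5ccccc5)c(OCc5ccccc5)c3)[C@@H](O)C4)[C@H]2O)cc1OCc1ccccc1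
F3 | step 6 | (2R,3S,4S)-7,8-bis(benzyloxy)-2-[3,4-bis(benzyloxy)phenyl]-4-[(2R,3S)-5,7-bis(benzyloxy)-2-[3,4-bis(benzyloxy)phenyl]-3-hydroxychroman-8-yl]chromane-2,3-diol, hemiketal with 2-OH cis to 3-OH | c1ccccc1COc1ccc([C@@]2(O)Oc3c(ccc(OCc4ccccc4)c3OCc3ccccc3)[C@@H](c3c(OCc4ccccc4)cc(OCc4ccccc4)c4c3O[C@H](c3ccc(OCc5ccccc5)c(OCc5ccccc5)c3)[C@@H](O)C4)[C@@H]2O)cc1OCc1ccccc1
F0 | step 3 | none | none
A1 | direct plan | 3,4-bis(benzyloxy)benzaldehyde 2,3-bis(benzyloxy)phenyl methyl acetal, racemic | COC(Oc1cccc(OCc2ccccc2)c1OCc1ccccc1)c1ccc(OCc2ccccc2)c(OCc2ccccc2)c1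
A2 | direct plan | (E)-2-[(2R,3S)-3,5,7,3',4'-penta-O-benzylcatechin-8-yl]vinyl acetate | CC(=O)O/C=C/c1c(OCc3ccccc3)cc(OCc3ccccc3)c2c1O[C@H](c1ccc(OCc3ccccc3)c(OCc3ccccc3)c1)[C@@H](OCc1ccccc1)C2
A3 | direct plan | (2R,3S,4S)-3-acetoxy-7,8-bis(benzyloxy)-2-[3,4-bis(benzyloxy)phenyl]-4-[(2R,3S)-penta-O-benzylcatechin-8-yl]chroman | c1ccccc1COc1ccc([C@H]2Oc3c(ccc(OCc4ccccc4)c3OCc3ccccc3)[C@@H](c3c(OCc4ccccc4)cc(OCc4ccccc4)c4c3O[C@H](c3ccc(OCc5ccccc5)c(OCc5ccccc5)c3)[C@@H](OCc3ccccc3)C4)[C@@H]2OC(C)=O)cc1OCc1ccccc1
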